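| setting | midnight | autumn | flask |
|---|---|---|---|
| substrate | 0.29 M (fed, over 80 s) | 0.29 M (fed, over 80 s) | 0.29 M (fed, over 80 s) |
| gas | 28 mM (held) | 28 mM (held) | 28 mM (held) |
| free catalyst | 0.063 mol% | 0.063 mol% | 0.063 mol% |
| second catalyst | 0.055 mol% | 0.083 mol% | 0.11 mol% |
| remark | run made earlier | run made earlier |  |
| time |  |  | 12 min |

| run | time / min | substrate / % | open intermediate / % | product / % |
|---|---|---|---|---|
| midnight | 0.500 | 36.0 | 1.4 | 0 |
| midnight | 1.33 | 90.3 | 9.0 | 0 |
| midnight | 3.00 | 71.1 | 28.1 | 0.9 |
| midnight | 8.00 | 34.4 | 59.5 | 6.1 |
| autumn | 2.00 | 82.4 | 16.4 | 0.5 |
| autumn | 4.00 | 60.9 | 36.0 | 2.5 |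
| autumn | 5.00 | 53.5 | 41.9 | 5.1 |
| autumn | 8.00 | 34.2 | 56.2 | 10.3 |

(standard deviation of a reading: 0.5 percentage points)

- at the start none of the gas is in solution
- percentages count the whole charge, also what has not yet gone in

- the largest share of what was charged as substrate, at 12 min belongs to (open intermediate / substrate / product)
- the largest share itself, whichever of these holds it, in percent of the substrate charged

Take the easy step first, the fraction of substrate left. Once the feed is over it falls by a steady factor per minute, a pseudo-first-order loss. The midnight run gives 0.145 /min and the autumn run 0.147 /min, so you may use their mean, 0.146 /min. Count the feed as a delay of half its dosing time, and this reckoning puts the substrate left in the flask at 19.1 % at 12 min.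

Now take what stands between open intermediate and product. Divide the product gained in each run's last window by the mean open intermediate and the window's length. Midnight reads 0.0237 /min and autumn 0.0353 /min. Their ratio, 1.49, reads close to the ratio of loadings, 1.51, so the bench rule, with the other charges held as in these runs, is that the drain follows the second catalyst. Scaled to the flask, the two readings give 0.0472 /min, the drain constant: the fraction of open intermediate turning to product each minute.

With k the substrate constant, d the drain, τ the time less the delay and s the substrate left, open intermediate is k/(k−d)·(e^(−dτ)−s). That gives 58.3 %, and I commit to that. The border is this: midnight's window spans open intermediate from 28.1 % to 59.5 %, a ratio of 2.12. My figure lies inside it, but below that span these last windows give no reading of the drain.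

The forecast names open intermediate at 55 %, lower than my figure, with a drain of 0.055 per minute against my 0.0472 /min, “though this rests on noisy data”.

The flask gives open intermediate at 58.3 %.

    reagent + catalyst intermediate → second catalyst + product (k = 1900 /M/min)
    second catalyst + open intermediate ⇌ catalyst intermediate (K = 5.30 /M, k = 21900 /M/min)
    reagent ⇌ dormant form (K = 7.80, k = 0.210 /min)
    substrate + free catalyst → free catalyst + open intermediate (k = 804 /M/min)
    gas ⇌ reagent, rate k5*(csat - [reagent]) (kL = 4.99 /min)

Open intermediate leads at 12 min partly through the undoing of catalyst intermediate into second catalyst and open intermediate, acting together with the time given. With that undoing struck out it stands at 24.9 % against 58.3 %, and left ten times as long at 0.0247 %. The drain constant had put this flask at 58.3 %. Carried to the neighbour read at 50 min, below the span, it gives 14.3 %, more than the 9.84 % standing there, and that neighbour's largest share has passed to product, at 90.1 %.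

The data are simulated on assumed constants, noise included.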